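**Plan**

- Retrosynthesis: the C20 aldehyde and C19 acid are unmasked from a temporary 19,20-δ-lactone. The cuts are then C13–C16 (ring D), C3–C4 (ring A), C4–C5 (tethered propanoate), C10–C1, C9–C10 (ring B), C5=C10 and C5–C6 (glutaconate arm), and ring C back to pent-4-ynal, tert-butyl bromoacetate and methyl vinyl ketone.
- Forward: ring C (Robinson annulation, then a prochiral 4,4-disubstituted cyclohexadienone) → ring B (desymmetrising Michael addition) → temporary lactone ring → ring A (key alkylation) → ring D (gold-catalysed enol ether/alkyne cyclisation) → lactone opening and oxidation.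
- Stereochemistry: C8 and C9 come from the catalyst-controlled desymmetrisation, C10 from alkylation anti to ring C, C5 and C4 from the C20–O–C19 tether, C6 from equilibration, and C13 follows from C8.
- Enabling feature: C19 (on C4) and C20 (on C10) are 1,3-syn on the α-face of ring A. They can therefore be tied into a six-membered lactone (C4–C19–O–C20–C10–C5) that is not in the target. This ring makes the C4 enolate endocyclic and holds the C1–C3 chain on C10 over one face of it.

Key step: step 13

Remarks on the chemistry:
- Gibberellane numbering (C1–C20) is used for all intermediates. β is the face of ring B that carries 5-H, 9-H, C1, C7 and C15; α is the face that carries C20, C4, C11 and C14.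
- Centres that are racemic or left as epimer mixtures (they are erased or equilibrated later) carry no descriptor in the SMILES, and the name says so.
- The target is written as the open 20-aldehyde 19-acid; it may equilibrate with its 19,20-lactol.

Step 1
Reactants: 1 pent-4-ynal; 2 tert-butyl bromoacetate
Product: 4 tert-butyl 3-formylhex-5-ynoate (racemic), via pyrrolidine enamine 3 (not isolated)
Conditions: pyrrolidine (1.2 equiv), 4 Å MS, MeCN, 0 °C; then 2, 60 °C; then AcOH/NaOAc/H2O
Reagents that add atoms: pyrrolidine C1CCNC1 (its atoms stay only in 3)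
Why: Stork enamine alkylation: the aldehyde enamine is C-alkylated by the reactive α-bromo ester and hydrolysed, which joins C8 to C6 with C7 already in place as the tert-butyl ester; the racemic centre becomes prochiral in step 3.

Step 2
Reactants: 4 tert-butyl 3-formylhex-5-ynoate; 5 but-3-en-2-one
Product: 7 tert-butyl 2-[4-oxo-1-(prop-2-yn-1-yl)cyclohex-2-en-1-yl]acetate (racemic), via keto-aldehyde 6 (not isolated)
Conditions: pyrrolidine (30 mol %), AcOH (30 mol %), toluene, 60 → 90 °C
Reagents that add atoms: none
Why: Amine-catalysed Robinson annulation of an α,α-disubstituted aldehyde (enamine Michael addition, then intramolecular aldol condensation) builds ring C and makes C8 quaternary.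

Step 3
Reactants: 7 tert-butyl 2-[4-oxo-1-(prop-2-yn-1-yl)cyclohex-2-en-1-yl]acetate
Product: 8 tert-butyl 2-[4-oxo-1-(prop-2-yn-1-yl)cyclohexa-2,5-dien-1-yl]acetate (achiral)
Conditions: IBX (2.5 equiv), DMSO, 75 °C
Reagents that add atoms: none
Why: IBX dehydrogenation of the enone should give the cross-conjugated dienone, in which C8 is prochiral and flanked by two enantiotopic enone arms.

Step 4
Reactants: 8 tert-butyl 2-[4-oxo-1-(prop-2-yn-1-yl)cyclohexa-2,5-dien-1-yl]acetate; 9 2,2,2-trifluoroethyl formate
Product: 10 tert-butyl 3-oxo-2-[4-oxo-1-(prop-2-yn-1-yl)cyclohexa-2,5-dien-1-yl]propanoate (racemic; largely the hydroxymethylene enol)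
Conditions: LDA (2.2 equiv; one equivalent is held by the alkyne C–H), THF, −78 °C; 9; AcOH, −78 °C
Reagents that add atoms: none
Why: Claisen formylation of the ester enolate installs C5; the dienone has no enolisable hydrogen, and the formyl-ester anion cannot cyclise because its only carbon nucleophile (C6) would have to close a three-membered ring.

Step 5
Reactants: 10 tert-butyl 3-oxo-2-[4-oxo-1-(prop-2-yn-1-yl)cyclohexa-2,5-dien-1-yl]propanoate; 11 methyl (triphenylphosphoranylidene)acetate
Product: 12 1-tert-butyl 5-methyl (3E)-2-[4-oxo-1-(prop-2-yn-1-yl)cyclohexa-2,5-dien-1-yl]pent-3-enedioate (racemic at C6)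
Conditions: toluene, 80 °C
Reagents that add atoms: none
Why: Wittig olefination through the aldehyde tautomer adds C10 and C20 and completes a 2-substituted glutaconate; the stabilised ylide is too weak a base to ionise the product, so no uncatalysed (racemic) cyclisation should occur.

Step 6
Reactants: 12 1-tert-butyl 5-methyl (3E)-2-[4-oxo-1-(prop-2-yn-1-yl)cyclohexa-2,5-dien-1-yl]pent-3-enedioate
Product: 13 cis-fused bicyclic enone diester (3-tert-butyl 1-methyl 6-oxo-3a-propargyl-3a,6,7,7a-tetrahydro-1H-indene-1,3-dicarboxylate; 9-H cis to the propargyl group; C10 epimer mixture)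
Conditions: epi-quinine-derived tertiary amine–thiourea (10 mol %), toluene, −20 °C (the quinidine-derived pseudo-enantiomer would give the antipode)
Reagents that add atoms: none
Why: Organocatalytic desymmetrising intramolecular Michael addition (5-exo-trig) of the glutaconate (vinylogous malonate) anion through C10 onto C9; the catalyst chooses between the two enantiotopic enone arms, and the three-atom tether C6–C5–C10 allows only cis ring fusion, so C8 and C9 are fixed together.

Step 7
Reactants: 13 cis-fused bicyclic enone diester; 14 1-bromo-3-chloropropane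
Product: 15 C10-alkylated diester (3-tert-butyl 1-methyl 1-(3-chloropropyl)-6-oxo-3a-propargyl-3a,6,7,7a-tetrahydro-1H-indene-1,3-dicarboxylate; chloropropyl β and cis to 9-H)
Conditions: Cs2CO3, DMF, 0 → 25 °C
Reagents that add atoms: none
Why: C-alkylation of the delocalised C6–C5–C10 anion at its less hindered terminus C10 (C6 adjoins quaternary C8), with bromide displaced in preference to chloride; the electrophile should enter on the β-face, away from cis-fused ring C, which sets C10 and leaves the conjugated C5=C6 ester.

Step 8
Reactants: 15 C10-alkylated diester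
Product: 16 triisopropylsilyl enol ether (3-tert-butyl 1-methyl 1-(3-chloropropyl)-3a-propargyl-6-[(triisopropylsilyl)oxy]-3a,4,7,7a-tetrahydro-1H-indene-1,3-dicarboxylate)
Conditions: K-Selectride (1.1 equiv), THF, −78 °C; TIPSOTf, −78 → 0 °C
Reagents that add atoms: triisopropylsilyl triflate CC(C)[Si](C(C)C)(C(C)C)OS(=O)(=O)C(F)(F)F
Why: 1,4-Reduction of the β-unsubstituted cyclohexenone and O-silylation of the enolate should give the C12=C13 silyl enol ether regiospecifically; it masks the C12 ketone from the later bases and is the nucleophile for ring D.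

Step 9
Reactants: 16 triisopropylsilyl enol ether
Product: 17 primary alcohol (tert-butyl 1-(3-chloropropyl)-1-(hydroxymethyl)-3a-propargyl-6-[(triisopropylsilyl)oxy]-3a,4,7,7a-tetrahydro-1H-indene-3-carboxylate)
Conditions: LiBH4, THF–MeOH, 0 → 40 °C
Reagents that add atoms: none
Why: Chemoselective borohydride reduction of the methyl ester (C20) in the presence of the tert-butyl enoate, the silyl enol ether and the alkyl chloride.

Step 10
Reactants: 17 primary alcohol; 18 propanoyl chloride
Product: 19 propanoate ester of 17 (C20–O–CO–CH2CH3)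
Conditions: pyridine, DMAP (cat.), CH2Cl2, 0 °C
Reagents that add atoms: none
Why: Acylation of the neopentyl alcohol attaches C19, C4 and C18 to C20 through the temporary ester oxygen.

Step 11
Reactants: 19 propanoate ester
Product: 20 cis-fused δ-lactone chloride (C19–O–C20 lactone on ring B; 5β-H; C4 and C6 as epimer mixtures)
Conditions: LDA (2.2 equiv; part is held by the alkyne C–H), THF, −78 °C; AcOH, −78 °C
Reagents that add atoms: none
Why: Intramolecular Michael addition of the tethered propanoate enolate to the C5=C6 tert-butyl enoate (6-(enolendo)-exo-trig) forms C4–C5; the tether sits on the α-face at C10, so C4 is delivered α and 5-H becomes β, while the alkyl chloride is inert at −78 °C.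

Step 12
Reactants: 20 cis-fused δ-lactone chloride
Product: 21 cis-fused δ-lactone iodide
Conditions: NaI, NaHCO3, butan-2-one, 70 °C
Reagents that add atoms: sodium iodide [Na+].[I-]
Why: Finkelstein exchange gives the better leaving group only after the enolate chemistry of step 11 is over.

Step 13
Reactants: 21 cis-fused δ-lactone iodide
Product: 22 ring-A-closed 19,20-lactone tert-butyl ester (8-propargyl; 12-[(triisopropylsilyl)oxy]-12-ene; C19 α, C18 β, 5β-H, 6β-CO2t-Bu, 9β-H)
Conditions: KHMDS (2.2 equiv; part is held by the alkyne C–H), THF–DMPU, −78 → 0 °C; then t-BuOH (10 equiv), 25 °C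
Reagents that add atoms: none
Why: Deprotonation of the δ-lactone at C4 (the most acidic C–H; the hindered tert-butyl ester C–H at C6 is about five pKa units weaker) gives an endocyclic potassium lactone enolate that displaces iodide at C3 in an intramolecular SN2 alkylation; the closest known reaction type is the intramolecular alkylation of ester and lactone enolates by ω-halides to form bridged bicycles with a quaternary α-carbon. Ring A closes in the 6-(enolexo)-exo-tet mode and the product is a 2-oxabicyclo[3.3.1]nonan-3-one, so the temporary lactone becomes the 1,3-diaxial bridge of a chair ring A. The new quaternary centre C4 is controlled by the tether alone: C19 is locked in the lactone ring cis to C20, and the C1–C3 chain on C10 can reach C4 only when it is axial on the lactone ring, so C3 bonds to the enolate face syn to the chain and C18 is left β (equatorial on ring A). The trans A/B fusion follows from C10 (step 7) and C5 (step 11). The step needs site selectivity (C4 over C6; O-alkylation would need an eight-membered ring) and substitution over elimination, which the acidity gap, the silazide base, the potassium enolate and the iodide should secure. After ring closure, the t-BuOK formed on adding t-BuOH equilibrates C6, the only remaining acidic centre, to the expectedly more stable 6β-ester (trans to C4, on the convex face).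

Step 14
Reactants: 22 ring-A-closed 19,20-lactone tert-butyl ester
Product: 23 12-oxo-GA15 tert-butyl ester (tert-butyl 12-oxogibberell-16-en-7-oate 19,20-lactone)
Conditions: Ph3PAuCl/AgBF4 (5 mol %), CH2Cl2–H2O (10:1), 40 °C
Reagents that add atoms: none
Why: Gold(I)-catalysed Conia-ene-type carbocyclisation of the silyl enol ether onto the terminal alkyne (5-exo-dig) forms C13–C16 and gives the 12-ketone and the 16-methylene directly; the bridge can only form cis across ring C, so C13 follows from C8.

Step 15
Reactants: 23 12-oxo-GA15 tert-butyl ester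
Product: 25 12-oxo-GA15 (7-acid 19,20-lactone), via bis(trimethylsilyl) derivative 24 (not isolated)
Conditions: TMSOTf (3 equiv), 2,6-lutidine, CH2Cl2, 0 °C; aq. citric acid/THF
Reagents that add atoms: trimethylsilyl triflate C[Si](C)(C)OS(=O)(=O)C(F)(F)F (silicon stays only in 24)
Why: Silyl-triflate cleavage of the tert-butyl ester (loss of isobutene) avoids protic acid and so spares the exocyclic alkene; the silyl ester and the transient C11=C12 silyl enol ether are hydrolysed on work-up.

Step 16
Reactants: 25 12-oxo-GA15
Product: 27 diallyl 20-hydroxy-12-oxogibberell-16-ene-7,19-dioate, via dipotassium seco-acid salt 26 (not isolated)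
Conditions: KOH, MeOH–H2O, 70 °C; CO2 to pH 9, evaporate; allyl bromide, DMF, 25 °C; used crude
Reagents that add atoms: potassium hydroxide [K+].[OH-]; allyl bromide C=CCBr
Why: Saponification opens the temporary lactone, and O-alkylation of the two carboxylates in the same flask prevents relactonisation on acidification and leaves the 20-hydroxyl free.

Step 17
Reactants: 27 diallyl 20-hydroxy-12-oxogibberell-16-ene-7,19-dioate
Product: 28 diallyl 12,20-dioxogibberell-16-ene-7,19-dioate
Conditions: Dess–Martin periodinane, NaHCO3, CH2Cl2, 0 → 25 °C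
Reagents that add atoms: none
Why: Dess–Martin oxidation of the neopentyl primary alcohol gives the C20 aldehyde, which has no α-hydrogen and cannot epimerise.

Step 18
Reactants: 28 diallyl 12,20-dioxogibberell-16-ene-7,19-dioate
Product: 29 12,20-dioxogibberell-16-ene-7,19-dioic acid (12-oxo-GA24; the target)
Conditions: Pd(PPh3)4 (5 mol %), morpholine, THF, 25 °C; work-up at pH 3
Reagents that add atoms: none
Why: Palladium(0)-catalysed allyl transfer to morpholine (Tsuji–Trost deallylation) frees both acids under neutral conditions that the aldehyde, the ketone and the exocyclic alkene should tolerate.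

**Compound list**

1 | pent-4-ynal | C#CCCC=O | starting material
2 | tert-butyl bromoacetate | BrCC(=O)OC(C)(C)C | starting material
3 | 1-[(1E)-pent-1-en-4-yn-1-yl]pyrrolidine | C#CC/C=C/N1CCCC1 | intermediate (not isolated)
4 | tert-butyl 3-formylhex-5-ynoate (racemic) | C#CCC(C=O)CC(=O)OC(C)(C)C | intermediate
5 | but-3-en-2-one | C=CC(C)=O | starting material
6 | tert-butyl 3-formyl-6-oxo-3-(prop-2-yn-1-yl)heptanoate (racemic) | C#CCC(C=O)(CCC(C)=O)CC(=O)OC(C)(C)C | intermediate (not isolated)
7 | tert-butyl 2-[4-oxo-1-(prop-2-yn-1-yl)cyclohex-2-en-1-yl]acetate (racemic) | C#CCC1(CC(=O)OC(C)(C)C)C=CC(=O)CC1 | intermediate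
8 | tert-butyl 2-[4-oxo-1-(prop-2-yn-1-yl)cyclohexa-2,5-dien-1-yl]acetate | C#CCC1(CC(=O)OC(C)(C)C)C=CC(=O)C=C1 | intermediate
9 | 2,2,2-trifluoroethyl formate | O=COCC(F)(F)F | starting material
10 | tert-butyl 3-oxo-2-[4-oxo-1-(prop-2-yn-1-yl)cyclohexa-2,5-dien-1-yl]propanoate (racemic) | C#CCC1(C(C=O)C(=O)OC(C)(C)C)C=CC(=O)C=C1 | intermediate
11 | methyl (triphenylphosphoranylidene)acetate | COC(=O)C=P(c1ccccc1)(c1ccccc1)c1ccccc1 | starting material
12 | 1-tert-butyl 5-methyl (3E)-2-[4-oxo-1-(prop-2-yn-1-yl)cyclohexa-2,5-dien-1-yl]pent-3-enedioate (racemic at C6) | C#CCC1(C(/C=C/C(=O)OC)C(=O)OC(C)(C)C)C=CC(=O)C=C1 | intermediate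
13 | cis-fused bicyclic enone diester (C8, C9 set; C10 epimers) | C#CC[C@]23C=CC(=O)C[C@H]2C(C(=O)OC)C=C3C(=O)OC(C)(C)C | intermediate
14 | 1-bromo-3-chloropropane | ClCCCBr | starting material
15 | C10-(3-chloropropyl) diester | C#CC[C@]23C=CC(=O)C[C@H]2[C@](C(=O)OC)(CCCCl)C=C3C(=O)OC(C)(C)C | intermediate
16 | triisopropylsilyl enol ether of 15 (C12=C13) | C#CC[C@]23CC=C(O[Si](C(C)C)(C(C)C)C(C)C)C[C@H]2[C@](C(=O)OC)(CCCCl)C=C3C(=O)OC(C)(C)C | intermediate
17 | C20 primary alcohol | C#CC[C@]23CC=C(O[Si](C(C)C)(C(C)C)C(C)C)C[C@H]2[C@](CO)(CCCCl)C=C3C(=O)OC(C)(C)C | intermediate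
18 | propanoyl chloride | CCC(Cl)=O | starting material
19 | C20 propanoate ester | C#CC[C@]23CC=C(O[Si](C(C)C)(C(C)C)C(C)C)C[C@H]2[C@](COC(=O)CC)(CCCCl)C=C3C(=O)OC(C)(C)C | intermediate
20 | cis-fused 19,20-δ-lactone chloride (5β-H; C4, C6 epimers) | C#CC[C@]23CC=C(O[Si](C(C)C)(C(C)C)C(C)C)C[C@H]2[C@@]4(CCCCl)COC(=O)C(C)[C@H]4C3C(=O)OC(C)(C)C | intermediate
21 | cis-fused 19,20-δ-lactone iodide (5β-H; C4, C6 epimers) | C#CC[C@]23CC=C(O[Si](C(C)C)(C(C)C)C(C)C)C[C@H]2[C@@]4(CCCI)COC(=O)C(C)[C@H]4C3C(=O)OC(C)(C)C | intermediate
22 | ring-A-closed 19,20-lactone tert-butyl ester (8-propargyl, 12-silyl enol ether) | C#CC[C@]23CC=C(O[Si](C(C)C)(C(C)C)C(C)C)C[C@H]2[C@]14CCC[C@@](C)(C(=O)OC4)[C@H]1[C@@H]3C(=O)OC(C)(C)C | intermediate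
23 | 12-oxo-GA15 tert-butyl ester | C=C1C[C@]23C[C@H]1C(=O)C[C@H]2[C@]14CCC[C@@](C)(C(=O)OC4)[C@H]1[C@@H]3C(=O)OC(C)(C)C | intermediate
24 | trimethylsilyl ester and C11=C12 trimethylsilyl enol ether of 25 | C=C1C[C@]23C[C@H]1C(O[Si](C)(C)C)=C[C@H]2[C@]14CCC[C@@](C)(C(=O)OC4)[C@H]1[C@@H]3C(=O)O[Si](C)(C)C | intermediate (not isolated)
25 | 12-oxo-GA15 (7-acid 19,20-lactone) | C=C1C[C@]23C[C@H]1C(=O)C[C@H]2[C@]14CCC[C@@](C)(C(=O)OC4)[C@H]1[C@@H]3C(=O)O | intermediate
26 | dipotassium 20-hydroxy-12-oxogibberell-16-ene-7,19-dioate | C=C1C[C@]23C[C@H]1C(=O)C[C@H]2[C@]1(CO)CCC[C@@](C)(C(=O)[O-])[C@H]1[C@@H]3C(=O)[O-].[K+].[K+] | intermediate (not isolated)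
27 | diallyl 20-hydroxy-12-oxogibberell-16-ene-7,19-dioate | C=C1C[C@]23C[C@H]1C(=O)C[C@H]2[C@]1(CO)CCC[C@@](C)(C(=O)OCC=C)[C@H]1[C@@H]3C(=O)OCC=C | intermediate
28 | diallyl 12,20-dioxogibberell-16-ene-7,19-dioate | C=C1C[C@]23C[C@H]1C(=O)C[C@H]2[C@]1(C=O)CCC[C@@](C)(C(=O)OCC=C)[C@H]1[C@@H]3C(=O)OCC=C | intermediate
29 | 12,20-dioxogibberell-16-ene-7,19-dioic acid (12-oxo-GA24, CNP0412196.1) | C=C1C[C@]23C[C@H]1C(=O)C[C@H]2[C@]1(C=O)CCC[C@@](C)(C(=O)O)[C@H]1[C@@H]3C(=O)O | target

**Totals and risks**

Total step count: 18. Longest linear sequence: 18 steps (from pent-4-ynal).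

Steps most likely to fail:

1. Step 6 (desymmetrisation). What may go wrong: weak discrimination between the two enantiotopic enone arms by a vinylogous-malonate donor, or an uncatalysed racemic ring closure that outruns the catalyst. Fallback, from 12: change the mechanism from base to nucleophilic catalysis. An amino-acid-derived chiral bifunctional phosphine should run a Rauhut–Currier desymmetrisation: the phosphine adds to C5 of the enoate, the C10 ester enolate adds to C9, and the phosphine is expelled. This should give the cyclopentene diester F1 (C5=C10 isomer of 13). Under the conditions of step 7, F1 is deprotonated at C6 to the same delocalised anion and alkylated at C10, so the route is rejoined at 15.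

2. Step 13 (key ring closure). What may go wrong: deprotonation at C6 instead of C4 followed by C6–C3 alkylation, or a substitution at the fully substituted enolate carbon that is too slow and loses to elimination. Fallback, from 17: generate the C4 enolate regiospecifically and without an amide base.
   - Esterification with diethylphosphonoacetic acid (DCC, DMAP) should give the phosphonoacetate F2.
   - Cs2CO3 should bring about the tethered Michael addition to the α-phosphono lactone F3.
   - Horner–Wadsworth–Emmons reaction with formaldehyde (K2CO3, aq. HCHO) should give the α-methylene lactone F4.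
   - NaI should give the corresponding iodide F5.
   - L-Selectride (THF, −78 → 0 °C) then adds hydride to the exocyclic methylene carbon (which becomes C18). The resulting lactone enolate should close ring A as in step 13, and the same t-BuOH/t-BuOK equilibration returns to 22.

3. Step 5 (olefination). What may go wrong: slow Wittig reaction of a hindered, largely enolised formyl ester, with deformylation on prolonged heating. Fallback, from 10: use the enol as an electrophile. TsCl/N-methylimidazole/Et3N should give the enol tosylate F6, and palladium-catalysed Negishi coupling with the Reformatsky reagent of methyl bromoacetate should give the β,γ-unsaturated diester F7. F7 is the deconjugated tautomer of 12 and gives the same anion under the conditions of step 6, so the route is rejoined at 13.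

Further compounds
F1 | step 6 | cyclopentene diester, C5=C10 isomer of 13 (C6 epimers) | C#CC[C@]23C=CC(=O)C[C@H]2C(C(=O)OC)=CC3C(=O)OC(C)(C)C
F2 | step 13 | C20 (diethoxyphosphoryl)acetate of 17 | C#CC[C@]23CC=C(O[Si](C(C)C)(C(C)C)C(C)C)C[C@H]2[C@](COC(=O)CP(=O)(OCC)OCC)(CCCCl)C=C3C(=O)OC(C)(C)C
F3 | step 13 | α-(diethoxyphosphoryl) δ-lactone chloride (C4, C6 epimers) | C#CC[C@]23CC=C(O[Si](C(C)C)(C(C)C)C(C)C)C[C@H]2[C@@]4(CCCCl)COC(=O)C(P(=O)(OCC)OCC)[C@H]4C3C(=O)OC(C)(C)C
F4 | step 13 | α-methylene δ-lactone chloride (C6 epimers) | C#CC[C@]23CC=C(O[Si](C(C)C)(C(C)C)C(C)C)C[C@H]2[C@@]4(CCCCl)COC(=O)C(=C)[C@H]4C3C(=O)OC(C)(C)C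
F5 | step 13 | α-methylene δ-lactone iodide (C6 epimers) | C#CC[C@]23CC=C(O[Si](C(C)C)(C(C)C)C(C)C)C[C@H]2[C@@]4(CCCI)COC(=O)C(=C)[C@H]4C3C(=O)OC(C)(C)C
F6 | step 5 | enol tosylate of 10 | C#CCC1(C=CC(=O)C=C1)C(=COS(=O)(=O)c1ccc(C)cc1)C(=O)OC(C)(C)C
F7 | step 5 | 1-tert-butyl 5-methyl 2-[4-oxo-1-(prop-2-yn-1-yl)cyclohexa-2,5-dien-1-yl]pent-2-enedioate | C#CCC1(C=CC(=O)C=C1)C(=CCC(=O)OC)C(=O)OC(C)(C)C
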